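## Retrosynthetic overview

1. Numbering: decalin C1–C10 (ring A = C1–C5 and C10, ring B = C5–C10), side chain C11–C19 on C9 (sulfate on C12, methyl on C13), then the arene. Late disconnections: the O-sulfate, the hydroquinone (carried as its dimethyl ether and unveiled through the quinone), and C16–C17 (B-alkyl Suzuki coupling of a terminal alkene with an (E)-vinyl iodide).
2. C11–C12 and the C12 carbinol centre: hydroboration of a C9 exocyclic methylene (α-face, sets C9), then lithiation–borylation with a (+)-sparteine-lithiated carbamate that brings C13 from an Evans alkylation.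
3. Ring A: one annulation onto a ring B keto aldehyde. Vinyltriphenylphosphonium bromide supplies C2–C3; a C4 tertiary radical (hydrogen-atom transfer to an isopropenyl group) forms C3–C4; the resulting ylide forms C1–C2 by intramolecular Wittig olefination on a C10 formyl group; C1=C2 is then hydrogenated.
4. Enabling feature: C4 of ring A is a quaternary carbon with two methyl groups directly on ring-fusion carbon C5, hence the tertiary radical of an isopropenyl group. C1 is a CH2 on the quaternary C10, hence a non-enolisable aldehyde carbon, and C2 and C3 are bare CH2 groups. Ring B with its C8 methyl, C7=C8 alkene, C9 oxygen and C5 isopropenyl is the ring of (R)-carvone.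
5. Ring order: ring B is bought as (R)-carvone (C10 made quaternary by methylation, then hydroxymethylation), ring A is closed in step 4, the arene is bought and joined in step 13.

Key step: step 4

Remark: the target is drawn as the free hydrogen sulfate; the sodium salt is made first and protonated only in the last cold work-up, because the free acid is expected to be the least stable form.
Remark: "decalinyl" below means (1S,4aS,8aS)-2,5,5,8a-tetramethyl-1,4,4a,5,6,7,8,8a-octahydronaphthalen-1-yl (C9 is its point of attachment).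

## Route

Step 1
Reactants: 1 (R)-carvone
Product: 3 (5R,6S)-2,6-dimethyl-5-(prop-1-en-2-yl)cyclohex-2-en-1-one (trans-6-methylcarvone), via lithium dienolate 2 (not isolated)
Conditions: LiN(i-Pr)2, THF, −78 °C; then MeI, −78 → 0 °C
Reagents that add atoms: iodomethane, CI
Why: Kinetic α′-deprotonation gives the cross-conjugated dienolate, and enolate alkylation should occur mainly anti to the isopropenyl group; the epimer composition at this carbon does not matter because the centre is re-enolised in step 2.

Step 2
Reactants: 3 (5R,6S)-2,6-dimethyl-5-(prop-1-en-2-yl)cyclohex-2-en-1-one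
Product: 5 (5S,6R)-6-(hydroxymethyl)-2,6-dimethyl-5-(prop-1-en-2-yl)cyclohex-2-en-1-one, via lithium enolate 4 (not isolated)
Conditions: LiN(i-Pr)2, THF, −78 °C; then CH2O (gas, cracked from paraformaldehyde), −78 °C; AcOH quench
Reagents that add atoms: formaldehyde, C=O
Why: Aldol addition (hydroxymethylation) of the tetrasubstituted enolate: the neighbouring isopropenyl group sits pseudoaxial to avoid allylic strain with the enolate methyl and shields its own face, so CH2OH should enter trans to it and the methyl ends cis, which is the C10 configuration of the target.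

Step 3
Reactants: 5 (5S,6R)-6-(hydroxymethyl)-2,6-dimethyl-5-(prop-1-en-2-yl)cyclohex-2-en-1-one
Product: 6 (1R,6S)-1,3-dimethyl-2-oxo-6-(prop-1-en-2-yl)cyclohex-3-ene-1-carbaldehyde
Conditions: Dess–Martin periodinane, CH2Cl2, 0 °C → rt
Reagents that add atoms: none
Why: Dess–Martin oxidation of the neopentyl primary alcohol under near-neutral conditions should give the non-enolisable β-keto aldehyde without retro-aldol or retro-Claisen cleavage; no stereocentre is touched.

Step 4
Reactants: 6 (1R,6S)-1,3-dimethyl-2-oxo-6-(prop-1-en-2-yl)cyclohex-3-ene-1-carbaldehyde; 7 vinyltriphenylphosphonium bromide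
Product: 9 (4aS,8aS)-2,5,5,8a-tetramethyl-4a,5,6,8a-tetrahydronaphthalen-1(4H)-one, via phosphonium ylide 8 (not isolated)
Conditions: Fe(acac)3 (cat.), Ph(i-PrO)SiH2, 7 (3 equiv), THF/MeCN, 0 °C → rt
Reagents that add atoms: none
Why: Proposed new method: the trivalent iron hydride formed from Fe(acac)3 and the silane should transfer a hydrogen atom to the CH2 terminus of the isopropenyl group of 6 (creating the second C4 methyl); the nucleophilic tertiary C4 radical adds to the CH2 terminus of the electrophilic vinylphosphonium salt 7 (bond C3–C4), and the α-phosphonio radical, which is at least as easily reduced as an α-carbonyl radical, is reduced by divalent iron to the non-stabilised ylide 8. The ylide carbon then closes ring A on the C10 formyl group by intramolecular Wittig olefination (bond C1–C2, formed as C1=C2 by 6-exo-trig attack on the C=O and loss of Ph3P=O from the oxaphosphetane). The closest known reaction types are the iron-hydride radical conjugate addition–aldol annulations of alkenyl carbonyl compounds with enals (radical–polar crossover), radical additions to vinylphosphonium salts that end in a Wittig olefination, and the Schweizer annulation of vinylphosphonium salts. No new stereocentre is formed: C4 carries two methyl groups, and the trans ring fusion is inherited from C5 and C10, whose reacting substituents are trans and diequatorial. The step needs hydrogen-atom transfer to the electron-rich 1,1-disubstituted alkene and not to the electron-poor trisubstituted enone alkene, capture of the radical by excess 7 faster than its reduction, and olefination of the aldehyde only; the last is secured because the aldehyde cannot enolise and closure on the C9 ketone would give a bridgehead alkene.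

Step 5
Reactants: 9 (4aS,8aS)-2,5,5,8a-tetramethyl-4a,5,6,8a-tetrahydronaphthalen-1(4H)-one
Product: 10 (4aS,8aS)-2,5,5,8a-tetramethyl-4a,5,6,7,8,8a-hexahydronaphthalen-1(4H)-one
Conditions: H2 (1 atm), RhCl(PPh3)3 (cat.), benzene, rt
Reagents that add atoms: none
Why: Homogeneous hydrogenation should reduce the cis-disubstituted C1=C2 alkene and leave the trisubstituted, conjugated C7=C8 alkene and the ketone alone; no stereocentre is formed.

Step 6
Reactants: 10 (4aS,8aS)-2,5,5,8a-tetramethyl-4a,5,6,7,8,8a-hexahydronaphthalen-1(4H)-one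
Product: 11 (4aS,8aS)-2,5,5,8a-tetramethyl-1-methylidene-1,4,4a,5,6,7,8,8a-octahydronaphthalene (drima-7,9(11)-diene)
Conditions: Ph3PCH3Br, KN(SiMe3)2, toluene, 0 → 90 °C
Reagents that add atoms: methyltriphenylphosphonium bromide, C[P+](c1ccccc1)(c1ccccc1)c1ccccc1.[Br-]
Why: Wittig methylenation of a ketone that cannot enolise toward C10, run hot as is usual for 2,6,6-trisubstituted cyclohexenones, should give the exocyclic 1,3-diene.

Step 7
Reactants: 12 (S)-4-benzyl-3-propionyloxazolidin-2-one
Product: 14 (S)-4-benzyl-3-[(R)-2-methylpent-4-enoyl]oxazolidin-2-one, via sodium enolate 13 (not isolated)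
Conditions: NaN(SiMe3)2, THF, −78 °C; then allyl iodide, −78 → −45 °C
Reagents that add atoms: allyl iodide, C=CCI
Why: Evans asymmetric alkylation: the chelated (Z)-enolate is alkylated on the face opposite the benzyl group of the auxiliary, which sets the (R) methyl-bearing centre (C13 of the target).

Step 8
Reactants: 14 (S)-4-benzyl-3-[(R)-2-methylpent-4-enoyl]oxazolidin-2-one
Product: 15 (R)-2-methylpent-4-en-1-ol
Conditions: LiBH4, MeOH (1 equiv), Et2O, 0 °C
Reagents that add atoms: none
Why: Reductive cleavage of the N-acyl oxazolidinone should give the primary alcohol without touching the α-stereocentre or the alkene.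

Step 9
Reactants: 15 (R)-2-methylpent-4-en-1-ol
Product: 16 (R)-2-methylpent-4-en-1-yl N,N-diisopropylcarbamate
Conditions: i-Pr2NC(O)Cl, Et3N, CH2Cl2, reflux
Reagents that add atoms: N,N-diisopropylcarbamoyl chloride, CC(C)N(C(C)C)C(Cl)=O
Why: O-Carbamoylation of the primary alcohol installs the directing and leaving group needed for α-lithiation and 1,2-migration.

Step 10
Reactants: 11 drima-7,9(11)-diene; 16 (R)-2-methylpent-4-en-1-yl N,N-diisopropylcarbamate
Product: 21 (2R,3R)-1-decalinyl-3-methylhex-5-en-2-ol, via alkylborane 17 (not isolated), via lithiated carbamate 18 (not isolated), via boronate complex 19 (not isolated), via rearranged borane 20 (not isolated)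
Conditions: 11, 9-BBN, THF, 0 °C → rt; 16, s-BuLi, (+)-sparteine, Et2O, −78 °C; solutions combined at −78 °C, then → rt; then NaOH, H2O2, 0 °C
Reagents that add atoms: hydrogen peroxide, OO
Why: Hydroboration puts boron on the terminal C11 and hydrogen on C9 from the α face, opposite the axial C10 methyl (sets C9); the (+)-sparteine-controlled lithiated carbamate then forms the boronate with retention, C11 migrates with inversion and expels the carbamate (lithiation–borylation, a 1,2-metallate rearrangement), and oxidation with retention should give the (12R) alcohol.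

Step 11
Reactants: 22 2,5-dimethoxybenzyl chloride
Product: 23 2-(but-2-yn-1-yl)-1,4-dimethoxybenzene
Conditions: CH3C≡CMgBr, CuBr·SMe2 (cat.), THF, 0 → 60 °C
Reagents that add atoms: 1-propynylmagnesium bromide, CC#C[Mg]Br
Why: Copper-catalysed coupling of an alkynyl Grignard reagent with a benzylic chloride should give the 1-aryl-but-2-yne by substitution at the benzylic carbon.

Step 12
Reactants: 23 2-(but-2-yn-1-yl)-1,4-dimethoxybenzene
Product: 25 2-[(2E)-3-iodobut-2-en-1-yl]-1,4-dimethoxybenzene, via alkenylzirconocene chloride 24 (not isolated)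
Conditions: Cp2Zr(H)Cl, THF, rt → 50 °C; then I2, 0 °C
Reagents that add atoms: iodine, II
Why: Hydrozirconation is a syn addition that, after equilibration with excess reagent, places zirconium on the less hindered methyl-bearing alkyne carbon; iodinolysis with retention should give the (E)-vinyl iodide.

Step 13
Reactants: 21 (2R,3R)-1-decalinyl-3-methylhex-5-en-2-ol; 25 2-[(2E)-3-iodobut-2-en-1-yl]-1,4-dimethoxybenzene
Product: 27 (2R,3R,7E)-1-decalinyl-9-(2,5-dimethoxyphenyl)-3,7-dimethylnon-7-en-2-ol, via bis-boryl adduct 26 (not isolated)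
Conditions: 21, 9-BBN (2.2 equiv), THF, rt; then 25, Pd(dppf)Cl2 (cat.), NaOH (aq.), THF, 60 °C
Reagents that add atoms: none
Why: 9-BBN should hydroborate only the terminal alkene (the hydroxyl is carried as its borinate, the trisubstituted C7=C8 alkene is inert), and the B-alkyl Suzuki–Miyaura coupling proceeds with retention of the vinyl iodide geometry, giving the (E) C17=C18 alkene.

Step 14
Reactants: 27 (2R,3R,7E)-1-decalinyl-9-(2,5-dimethoxyphenyl)-3,7-dimethylnon-7-en-2-ol
Product: 28 sodium (2R,3R,7E)-1-decalinyl-9-(2,5-dimethoxyphenyl)-3,7-dimethylnon-7-en-2-yl sulfate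
Conditions: SO3·pyridine, pyridine, 50 °C; then NaHCO3 (aq.)
Reagents that add atoms: sulfur trioxide–pyridine complex, O=S(=O)([O-])[n+]1ccccc1; sodium hydrogen carbonate, [Na+].OC(=O)[O-]
Why: O-Sulfation of the only hydroxyl group (the hydroquinone is still its dimethyl ether) under basic conditions; the C12–O bond is not broken, so the configuration is retained.

Step 15
Reactants: 28 sodium (2R,3R,7E)-1-decalinyl-9-(2,5-dimethoxyphenyl)-3,7-dimethylnon-7-en-2-yl sulfate
Product: 29 sodium (2R,3R,7E)-1-decalinyl-9-(3,6-dioxocyclohexa-1,4-dien-1-yl)-3,7-dimethylnon-7-en-2-yl sulfate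
Conditions: (NH4)2Ce(NO3)6, MeCN/H2O, 0 °C
Reagents that add atoms: water, O
Why: Oxidative demethylation of the 1,4-dimethoxyarene by tetravalent cerium (two one-electron oxidations with attack of water at the ipso carbons) should give the 1,4-benzoquinone; the alkyl sulfate and the trisubstituted alkenes should tolerate the short, cold treatment.

Step 16
Reactants: 29 sodium (2R,3R,7E)-1-decalinyl-9-(3,6-dioxocyclohexa-1,4-dien-1-yl)-3,7-dimethylnon-7-en-2-yl sulfate
Product: 31 target, via sodium salt 30 (not isolated)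
Conditions: Na2S2O4, THF/H2O, rt; then HCl (1 M), 0 °C, extraction
Reagents that add atoms: none
Why: Dithionite reduction of the quinone to the hydroquinone, then brief cold protonation of the sulfate; no carbon stereocentre is affected.

## Compound list

1 | (R)-carvone | CC1=CC[C@@H](C(C)=C)CC1=O | starting material
2 | lithium cross-conjugated dienolate of 1 | CC1=CC[C@@H](C(C)=C)C=C1O[Li] | intermediate
3 | (5R,6S)-2,6-dimethyl-5-(prop-1-en-2-yl)cyclohex-2-en-1-one | CC1=CC[C@@H](C(C)=C)[C@H](C)C1=O | intermediate
4 | lithium enolate of 3 | CC1=CC[C@@H](C(C)=C)C(C)=C1O[Li] | intermediate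
5 | (5S,6R)-6-(hydroxymethyl)-2,6-dimethyl-5-(prop-1-en-2-yl)cyclohex-2-en-1-one | CC1=CC[C@@H](C(C)=C)[C@](C)(CO)C1=O | intermediate
6 | (1R,6S)-1,3-dimethyl-2-oxo-6-(prop-1-en-2-yl)cyclohex-3-ene-1-carbaldehyde | CC1=CC[C@@H](C(C)=C)[C@](C)(C=O)C1=O | intermediate
7 | vinyltriphenylphosphonium bromide | C=C[P+](c1ccccc1)(c1ccccc1)c1ccccc1.[Br-] | starting material
8 | phosphonium ylide from addition of the C4 radical of 6 to 7 | CC1=CC[C@@H](C(C)(C)CC=P(c2ccccc2)(c2ccccc2)c2ccccc2)[C@](C)(C=O)C1=O | intermediate
9 | (4aS,8aS)-2,5,5,8a-tetramethyl-4a,5,6,8a-tetrahydronaphthalen-1(4H)-one | CC1=CC[C@H]2C(C)(C)CC=C[C@]2(C)C1=O | intermediate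
10 | (4aS,8aS)-2,5,5,8a-tetramethyl-4a,5,6,7,8,8a-hexahydronaphthalen-1(4H)-one | CC1=CC[C@H]2C(C)(C)CCC[C@]2(C)C1=O | intermediate
11 | (4aS,8aS)-2,5,5,8a-tetramethyl-1-methylidene-1,4,4a,5,6,7,8,8a-octahydronaphthalene (drima-7,9(11)-diene) | CC1=CC[C@H]2C(C)(C)CCC[C@]2(C)C1=C | intermediate
12 | (S)-4-benzyl-3-propionyloxazolidin-2-one | CCC(=O)N1[C@@H](Cc2ccccc2)COC1=O | starting material
13 | sodium (Z)-enolate of 12 | C/C=C(\O[Na])N1[C@@H](Cc2ccccc2)COC1=O | intermediate
14 | (S)-4-benzyl-3-[(R)-2-methylpent-4-enoyl]oxazolidin-2-one | C=CC[C@@H](C)C(=O)N1[C@@H](Cc2ccccc2)COC1=O | intermediate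
15 | (R)-2-methylpent-4-en-1-ol | C=CC[C@@H](C)CO | intermediate
16 | (R)-2-methylpent-4-en-1-yl N,N-diisopropylcarbamate | C=CC[C@@H](C)COC(=O)N(C(C)C)C(C)C | intermediate
17 | 9-[(1S,4aS,8aR)-decalinylmethyl]-9-borabicyclo[3.3.1]nonane (boron on C11, C9–H α) | CC1=CC[C@H]2C(C)(C)CCC[C@]2(C)[C@H]1CB1C2CCCC1CCC2 | intermediate
18 | (1R,2R)-1-lithio-2-methylpent-4-en-1-yl N,N-diisopropylcarbamate (sparteine ligand not drawn) | [Li][C@@H](OC(=O)N(C(C)C)C(C)C)[C@H](C)CC=C | intermediate
19 | lithium boronate from 17 and 18 | CC1=CC[C@H]2C(C)(C)CCC[C@]2(C)[C@H]1C[B-]1([C@@H](OC(=O)N(C(C)C)C(C)C)[C@H](C)CC=C)C2CCCC1CCC2.[Li+] | intermediate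
20 | secondary borane after 1,2-shift of C11 (boron on C12) | CC1=CC[C@H]2C(C)(C)CCC[C@]2(C)[C@H]1C[C@@H](B1C2CCCC1CCC2)[C@H](C)CC=C | intermediate
21 | (2R,3R)-1-decalinyl-3-methylhex-5-en-2-ol | CC1=CC[C@H]2C(C)(C)CCC[C@]2(C)[C@H]1C[C@@H](O)[C@H](C)CC=C | intermediate
22 | 2,5-dimethoxybenzyl chloride | COc1ccc(OC)c(CCl)c1 | starting material
23 | 2-(but-2-yn-1-yl)-1,4-dimethoxybenzene | CC#CCc1cc(OC)ccc1OC | intermediate
24 | (E)-alkenylzirconocene chloride from 23 (zirconium on the methyl-bearing carbon; cyclopentadienyl rings drawn σ-bound) | Cl[Zr](C1C=CC=C1)(C1C=CC=C1)/C(C)=C/Cc1cc(OC)ccc1OC | intermediate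
25 | 2-[(2E)-3-iodobut-2-en-1-yl]-1,4-dimethoxybenzene | I/C(C)=C/Cc1cc(OC)ccc1OC | intermediate
26 | bis(9-BBN) adduct of 21 (O-borinate on C12, B-alkyl on C16) | CC1=CC[C@H]2C(C)(C)CCC[C@]2(C)[C@H]1C[C@@H](OB1C2CCCC1CCC2)[C@H](C)CCCB1C2CCCC1CCC2 | intermediate
27 | (2R,3R,7E)-1-decalinyl-9-(2,5-dimethoxyphenyl)-3,7-dimethylnon-7-en-2-ol | CC1=CC[C@H]2C(C)(C)CCC[C@]2(C)[C@H]1C[C@@H](O)[C@H](C)CCC/C(C)=C/Cc1cc(OC)ccc1OC | intermediate
28 | sodium (2R,3R,7E)-1-decalinyl-9-(2,5-dimethoxyphenyl)-3,7-dimethylnon-7-en-2-yl sulfate | CC1=CC[C@H]2C(C)(C)CCC[C@]2(C)[C@H]1C[C@@H](OS(=O)(=O)[O-])[C@H](C)CCC/C(C)=C/Cc1cc(OC)ccc1OC.[Na+] | intermediate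
29 | sodium (2R,3R,7E)-1-decalinyl-9-(3,6-dioxocyclohexa-1,4-dien-1-yl)-3,7-dimethylnon-7-en-2-yl sulfate | CC1=CC[C@H]2C(C)(C)CCC[C@]2(C)[C@H]1C[C@@H](OS(=O)(=O)[O-])[C@H](C)CCC/C(C)=C/CC1=CC(=O)C=CC1=O.[Na+] | intermediate
30 | sodium salt of the target | CC1=CC[C@H]2C(C)(C)CCC[C@]2(C)[C@H]1C[C@@H](OS(=O)(=O)[O-])[C@H](C)CCC/C(C)=C/Cc1cc(O)ccc1O.[Na+] | intermediate
31 | target | CC1=CC[C@H]2C(C)(C)CCC[C@]2(C)[C@H]1C[C@@H](OS(=O)(=O)O)[C@H](C)CCC/C(C)=C/Cc1cc(O)ccc1O | target

## Step count and risks

Total step count: 16. Longest linear sequence: 11 steps (steps 1–6, 10, 13–16).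

Steps most likely to fail:

1. Step 4 (proposed new method). What may go wrong: reduction of the C4 radical by a second hydrogen-atom transfer before it meets 7, protonation of ylide 8 before it reaches the aldehyde, or loss of the formyl group by retro-Claisen cleavage. Fallback with known chemistry, from 6 back to 9: the iron-hydride radical conjugate addition–aldol annulation of 6 with acrolein (Fe(acac)3, PhSiH3, EtOH/ethylene glycol) should give ring A β-hydroxy aldehyde F1 (hydroxyl on C1, formyl on C2, mixture at both new centres). Acid-catalysed dehydration (TsOH, benzene, reflux) should give conjugated enal F2, and Tsuji–Wilkinson decarbonylation with stoichiometric RhCl(PPh3)3 in refluxing toluene should remove the formyl group and return 9.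

2. Step 10. What may go wrong: slow or poorly selective deprotonation of the β-branched carbamate (mismatch between the C13 centre and the diamine), migration of a ring carbon of the borabicycle in place of C11, or sluggish boronate formation at the hindered C11 borane. Fallback, from 11 back to 21: hydroboration of 11 with 9-BBN, carbonylation under CO in the presence of LiAlH(Ot-Bu)3 and buffered H2O2 oxidation should give homodrimenal F3. Evans syn-aldol addition of the dibutylboron enolate of 12 (n-Bu2BOTf, i-Pr2NEt, CH2Cl2, −78 → 0 °C) should give aldol adduct F4, with C12 and C13 set by the auxiliary. LiBH4 should cleave the auxiliary to give diol F5, tosylation of the primary hydroxyl (TsCl, pyridine) should give tosylate F6, and displacement with CH2=CHMgBr under CuI catalysis should give 21.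

3. Step 15. What may go wrong: solvolysis or elimination of the secondary sulfate in the acidic oxidising medium, or over-oxidation at the trisubstituted alkenes. Fallback, from 27 back to 29, with the order of events reversed: (NH4)2Ce(NO3)6 in MeCN/H2O on 27 should give quinone alcohol F7, whose only hydroxyl is then sulfated with SO3·NMe3 in DMF and converted with NaHCO3 into 29, so that the sulfate never meets tetravalent cerium.

## Further compounds

F1 | step 4 | ring A β-hydroxy aldehyde (C1 hydroxyl, C2 formyl, C9 ketone, C7=C8; mixture at C1 and C2) | CC1=CC[C@H]2C(C)(C)CC(C=O)C(O)[C@]2(C)C1=O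
F2 | step 4 | conjugated enal (C1=C2 with formyl on C2, C9 ketone, C7=C8) | CC1=CC[C@H]2C(C)(C)CC(C=O)=C[C@]2(C)C1=O
F3 | step 10 | homodrimenal, 2-decalinylacetaldehyde | CC1=CC[C@H]2C(C)(C)CCC[C@]2(C)[C@H]1CC=O
F4 | step 10 | (S)-4-benzyl-3-[(2S,3R)-4-decalinyl-3-hydroxy-2-methylbutanoyl]oxazolidin-2-one | CC1=CC[C@H]2C(C)(C)CCC[C@]2(C)[C@H]1C[C@@H](O)[C@H](C)C(=O)N1[C@@H](Cc3ccccc3)COC1=O
F5 | step 10 | (2R,3R)-4-decalinyl-2-methylbutane-1,3-diol | CC1=CC[C@H]2C(C)(C)CCC[C@]2(C)[C@H]1C[C@@H](O)[C@H](C)CO
F6 | step 10 | (2R,3R)-4-decalinyl-3-hydroxy-2-methylbutyl 4-methylbenzenesulfonate | CC1=CC[C@H]2C(C)(C)CCC[C@]2(C)[C@H]1C[C@@H](O)[C@H](C)COS(=O)(=O)c1ccc(C)cc1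
F7 | step 15 | 2-[(2E,7R,8R)-9-decalinyl-8-hydroxy-3,7-dimethylnon-2-en-1-yl]cyclohexa-2,5-diene-1,4-dione | CC1=CC[C@H]2C(C)(C)CCC[C@]2(C)[C@H]1C[C@@H](O)[C@H](C)CCC/C(C)=C/CC1=CC(=O)C=CC1=O
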